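The numbers in the tables were computed on assumed constants, and the scatter is random.

At early times the winter run reads G 49% and X 49%, level within the scatter of 1.5 percentage points, and L reads 0%. Later the two part.

| setting | noon | autumn | winter | flask |
|---|---|---|---|---|
| G | 0.50 M | 0.50 M | 0.50 M | 0.50 M |
| X | 0.50 M | 0.50 M | 0.50 M | 0.50 M |
| D | 0.75 M | 0.75 M | 1.5 M | 0.750 M |
| E | 0.25 mM | 1 mM | 0.50 mM | 0.50 mM |
| remark | run made earlier | run made earlier | run made earlier |  |
| time |  |  |  | 2.5 h |

- noon (time / h: X / %, G / %, L / %): 0.167: 47, 49, 0; 0.500: 48, 50, 2; 0.833: 50, 52, 1; 1.33: 46, 47, 0; 2.00: 50, 45, 2; 2.50: 46, 46, 5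
- autumn (time / h: X / %, G / %, L / %): 0.417: 51, 48, 0; 0.833: 47, 49, 5; 1.33: 46, 43, 5; 1.50: 46, 42, 4; 2.00: 46, 41, 7; 2.50: 44, 35, 10
- winter (time / h: X / %, G / %, L / %): 0.500: 49, 49, 0; 1.00: 48, 48, 6; 1.50: 50, 45, 4; 2.00: 45, 43, 4; 2.50: 46, 39, 5

(readings scatter by 1.5 percentage points)

- E is single-handed; G and X are mirror images of each other, charged as a racemate, each of them at the stated concentration
- as a solid, counted per litre of solution: D
- the numbers in the tables scatter by 1.5 percentage points (one standard deviation)
- at the start none of D is in solution

- whether the excess of X over G among what is left of the two reaches 98% by 2.5 h (yes / no)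
- the highest excess of X over G among what is left of the two up to 2.5 h

I follow one molecule of substrate. In each short interval it can react on E with dissolved D, and I assume that G and X meet the same partners, each with its own rate constant. Under that assumption, the log of the fraction of G left over the log of the fraction of X left stays fixed, however fast the clock runs. Pooling the last two rows of the autumn and winter runs, I read this ratio as 2.39. This reading, with its scatter, is the selectivity factor s.

The flask has the E of the winter run and half its D. The winter run ends at G 39% and X 46%, an excess (X minus G, over X plus G) of 8.24%.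

For the flask's clock I use the autumn run, which has the flask's D and 1 mM of E. It loses 15 points of G by 2.50 h. Scaled to 0.50 mM of E, that leaves G at 42.5%, and s puts X at 46.7%. The excess is then 4.72%. My figure for the flask is lower than the winter excess, but that excess is a reading from one G and one X, each scattering by 1.5 points, so I draw no reason from the gap. My answer is no, since this excess lies far below 98%.

The forecast says no and 5%, slightly above my figure. It calls the winter rate “only modestly faster than the roughly 2.8 %/h interpolated”.

The flask answers no, with a highest excess of 4.94%. At 2.50 h it keeps 83% of its charged G and 92% of its charged X.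

    Q + E + G → E + L (k = 0.550 L² mol⁻² s⁻¹)
    Q + E + X → E + Z (k = 0.250 L² mol⁻² s⁻¹)
    L ⇌ Z (k = 6.50 × 10⁻⁴ s⁻¹)
    Q ⇌ J (K = 14.0, k = 8.50 × 10⁻⁵ s⁻¹)
    D ⇌ Q, rate k5*(cs5 - [Q]) while solid is left; crystals form when [Q] > cs5 (solubility = 0.330 M, k = 1.20 × 10⁻⁴ s⁻¹)

Left until 6.0 h, the same flask keeps 57% of its G. With s at 2.39, I reckon 79.0% of its X left and an excess of 16.2%. That flask keeps 77% of its X, with a highest excess of 15.2%.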